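**Retrosynthetic overview**
- Feature: the furan ring (O1, C2, C3, C3a, C7a) hides an alkyne. C2 (bonded to O1 and the CH2CH2CO2Me chain) and C3 (bonded to C3a and aryl C1') are the two sp carbons of methyl pent-4-ynoate.
- Key disconnection: C3a–C3, O1–C2 and C3–C1' are cut together. This gives 5-(benzyloxy)-2-iodo-3-methylphenol, the alkyne and 1,3-bis(benzyloxy)-5-iodo-2,4-dimethylbenzene. Both benzene rings are bought, and the furan is the only ring made, in the penultimate step.
- Iodophenol: the ester carbon of methyl orsellinate marks the iodine position between OH and CH3. The sequence is 4-O-benzylation, a temporary MOM cap on the 2-OH (a free phenol would be iodinated at its ring C–H positions), saponification, ipso-iododecarboxylation and MOM removal.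
- Aryl iodide: its iodine is meta to both oxygens, so electrophilic or ipso-decarboxylative iodination cannot reach it. It is set by sterically controlled C–H borylation/iodination of 2,6-dimethoxytoluene. The second methyl comes from formylation and ionic reduction next to iodine, and the methyl ethers are then exchanged for benzyl ethers.
- End: one hydrogenolysis removes all three benzyl ethers.

Key step: step 11

Remark: the C3–C1' bond is a hindered biaryl-type axis, but the target is drawn without an axial descriptor. The axis is therefore treated as configurationally undefined, and there is no stereocentre to set.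

**Step 1**
Reactants: 1 methyl orsellinate (methyl 2,4-dihydroxy-6-methylbenzoate)
Product: 2 methyl 4-(benzyloxy)-2-hydroxy-6-methylbenzoate
Conditions: BnBr (1.05 equiv), K2CO3 (1.2 equiv), acetone, reflux
Reagents that add atoms: benzyl bromide, BrCc1ccccc1
Why: Williamson etherification; the 2-OH is held in a hydrogen bond to the ester carbonyl, so one equivalent of BnBr with a weak base should alkylate only the 4-OH.

**Step 2**
Reactants: 2 methyl 4-(benzyloxy)-2-hydroxy-6-methylbenzoate
Product: 3 methyl 4-(benzyloxy)-2-(methoxymethoxy)-6-methylbenzoate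
Conditions: NaH, MOMCl, DMF, 0 °C to rt
Reagents that add atoms: chloromethyl methyl ether, COCCl
Why: Williamson-type O-alkylation; irreversible deprotonation breaks the hydrogen bond and the phenoxide is capped as a base-stable acetal, so that iodine in step 4 meets no phenoxide whose ring C–H positions it could attack.

**Step 3**
Reactants: 3 methyl 4-(benzyloxy)-2-(methoxymethoxy)-6-methylbenzoate
Product: 4 4-(benzyloxy)-2-(methoxymethoxy)-6-methylbenzoic acid
Conditions: KOH (10 equiv), DMSO/H2O 4:1, 100 °C; then 1 M HCl to pH 4, 0 °C
Reagents that add atoms: potassium hydroxide, [K+].[OH-]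
Why: Saponification of a 2,6-disubstituted benzoate needs forcing alkali, to which the benzyl and MOM ethers are inert, and brief cold acidification to pH 4 should spare the acetal.

**Step 4**
Reactants: 4 4-(benzyloxy)-2-(methoxymethoxy)-6-methylbenzoic acid
Product: 5 5-(benzyloxy)-2-iodo-1-(methoxymethoxy)-3-methylbenzene
Conditions: I2 (2 equiv), K3PO4 (1 equiv), MeCN, 80–100 °C, sealed tube; aq. Na2S2O3 work-up
Reagents that add atoms: iodine, II
Why: Transition-metal-free decarboxylative ipso-iodination of an electron-rich benzoic acid; the carboxyl-bearing carbon is ortho to OMOM, para to OBn and flanked by two ortho groups, so CO2 is exchanged for iodine there, while I2 without acid or oxidant should be too weak an electrophile for the aryl ether C–H positions.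

**Step 5**
Reactants: 5 5-(benzyloxy)-2-iodo-1-(methoxymethoxy)-3-methylbenzene
Product: 6 5-(benzyloxy)-2-iodo-3-methylphenol
Conditions: conc. HCl (cat.), MeOH/THF, 40 °C
Reagents that add atoms: none
Why: Acid-catalysed acetal methanolysis frees the phenol, and the acid is dilute enough that the benzyl ether stays and protodeiodination of the activated C–I carbon should not set in.

**Step 6**
Reactants: 7 2,6-dimethoxytoluene (1,3-dimethoxy-2-methylbenzene)
Product: 9 5-iodo-1,3-dimethoxy-2-methylbenzene, via arylboronate 8 (not isolated)
Conditions: [Ir(OMe)(cod)]2 (1.5 mol %), 4,4'-di-tert-butyl-2,2'-bipyridine (3 mol %), B2pin2 (1.0 equiv), THF, 80 °C; evaporate; then CuI (10 mol %), 1,10-phenanthroline (20 mol %), KI (1.5 equiv), MeOH/H2O 4:1, air, 80 °C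
Reagents that add atoms: potassium iodide, [K+].[I-]; bis(pinacolato)diboron, CC1(C)OB(OC1(C)C)B1OC(C)(C)C(C)(C)O1 (its boryl group is held only by 8)
Why: Sterically controlled iridium-catalysed C–H borylation picks the only C–H without an ortho substituent (para to CH3, meta to both OMe), and copper-catalysed aerobic iododeboronation then puts iodine on that carbon.

**Step 7**
Reactants: 9 5-iodo-1,3-dimethoxy-2-methylbenzene
Product: 11 6-iodo-2,4-dimethoxy-3-methylbenzaldehyde, via iminium chloride 10 (not isolated)
Conditions: POCl3 (3 equiv), DMF, 0 to 90 °C; then ice/H2O, rt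
Reagents that add atoms: N,N-dimethylformamide, CN(C)C=O; water, O
Why: Vilsmeier–Haack formylation; the two free ring positions are equivalent and each is ortho to one OMe and para to the other, as in the well-behaved formylation of 1-halo-3,5-dimethoxybenzenes next to the halogen, and the first formyl group deactivates the ring against a second.

**Step 8**
Reactants: 11 6-iodo-2,4-dimethoxy-3-methylbenzaldehyde
Product: 12 1-iodo-3,5-dimethoxy-2,4-dimethylbenzene
Conditions: Et3SiH (3 equiv), TFA, CH2Cl2, 0 °C to rt
Reagents that add atoms: none
Why: Ionic hydrogenation; the ortho- and para-methoxy groups stabilise the benzylic cation that excess silane traps twice down to CH3, and the C–I bond (meta to both OMe, no metal hydride or hydrogenation catalyst present) should survive.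

**Step 9**
Reactants: 12 1-iodo-3,5-dimethoxy-2,4-dimethylbenzene
Product: 13 5-iodo-2,4-dimethylbenzene-1,3-diol
Conditions: BBr3 (3 equiv), CH2Cl2, −78 °C to rt; H2O
Reagents that add atoms: none
Why: Lewis-acid cleavage of aryl methyl ethers (boron complexation, then bromide attack at methyl), with no other group in the molecule that BBr3 could touch.

**Step 10**
Reactants: 13 5-iodo-2,4-dimethylbenzene-1,3-diol
Product: 14 1,3-bis(benzyloxy)-5-iodo-2,4-dimethylbenzene (iodine flanked by C–H and C–CH3)
Conditions: BnBr (2.4 equiv), K2CO3 (3 equiv), DMF, 60 °C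
Reagents that add atoms: benzyl bromide, BrCc1ccccc1
Why: Double Williamson etherification in a dipolar aprotic solvent, which favours O- over C-alkylation and is warm enough for the hydroxyl flanked by two methyl groups.

**Step 11**
Reactants: 6 5-(benzyloxy)-2-iodo-3-methylphenol; 15 methyl pent-4-ynoate; 14 1,3-bis(benzyloxy)-5-iodo-2,4-dimethylbenzene
Product: 17 methyl 3-[6-(benzyloxy)-3-[3,5-bis(benzyloxy)-2,4-dimethylphenyl]-4-methyl-1-benzofuran-2-yl]propanoate, via alkynylphenol 16 (not isolated)
Conditions: 6, 15 (1.2 equiv), PdCl2(PPh3)2 (5 mol %), CuI (2 mol %), Et3N, THF, Ar, rt to 40 °C until 6 is consumed; then 14 (2 equiv), dry K2CO3 (4 equiv), MeCN, 90 °C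
Reagents that add atoms: none
Why: Stage one is a Sonogashira coupling in which zerovalent palladium (formed from PdCl2(PPh3)2) inserts into the C–I bond of 6, the copper acetylide of 15 transmetalates and reductive elimination forges C3a–C3 of 16 at a temperature at which the free phenol does not yet add to the triple bond. In stage two the same catalyst inserts into the C–I bond of 14 and the resulting arylpalladium iodide (divalent palladium) binds the alkyne of 16 as a π-acid; the carbonate-generated phenoxide attacks the chain-bearing alkyne carbon anti to the metal (O1–C2), and the 3-benzofuranyl(aryl)palladium so formed collapses by reductive elimination to C3–C1', returning zerovalent palladium. The closest known reaction type is the one-pot three-component Sonogashira/Cacchi-type arylative annulation of 2-iodophenols, terminal alkynes and aryl iodides to 2,3-disubstituted benzofurans. The single ring closed, the furan, forms in the 5-endo-dig mode, and no stereocentre is created. Regiochemistry is built in: the phenol oxygen can reach only the distal alkyne carbon, so palladium and hence the aryl group must sit on C3, and the iodine of 6 between OH and CH3 fixes the 4-methyl/6-oxygen pattern. The selectivity to be won is arylative closure over proton-terminated cycloisomerisation to the 3-unsubstituted benzofuran, which is served by full consumption of 6 before heating, little CuI, an excess of 14 that keeps arylpalladium iodide as the resting state, and a dry carbonate base that holds the phenol as phenoxide and keeps proton sources scarce.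

**Step 12**
Reactants: 17 methyl 3-[6-(benzyloxy)-3-[3,5-bis(benzyloxy)-2,4-dimethylphenyl]-4-methyl-1-benzofuran-2-yl]propanoate
Product: 18 talarominine A, methyl 3-[3-(3,5-dihydroxy-2,4-dimethylphenyl)-6-hydroxy-4-methyl-1-benzofuran-2-yl]propanoate
Conditions: H2 (1 atm), 10% Pd/C, EtOAc/MeOH, rt
Reagents that add atoms: none
Why: Heterogeneous hydrogenolysis of the three benzylic C–O bonds, under which the methyl ester and the tetrasubstituted C2=C3 bond of the benzofuran should stay untouched.

**Compound list**
1 | methyl orsellinate (methyl 2,4-dihydroxy-6-methylbenzoate) | COC(=O)c1c(C)cc(O)cc1O | starting material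
2 | methyl 4-(benzyloxy)-2-hydroxy-6-methylbenzoate | COC(=O)c1c(C)cc(OCc2ccccc2)cc1O | intermediate
3 | methyl 4-(benzyloxy)-2-(methoxymethoxy)-6-methylbenzoate | COCOc1cc(OCc2ccccc2)cc(C)c1C(=O)OC | intermediate
4 | 4-(benzyloxy)-2-(methoxymethoxy)-6-methylbenzoic acid | COCOc1cc(OCc2ccccc2)cc(C)c1C(=O)O | intermediate
5 | 5-(benzyloxy)-2-iodo-1-(methoxymethoxy)-3-methylbenzene | COCOc1cc(OCc2ccccc2)cc(C)c1I | intermediate
6 | 5-(benzyloxy)-2-iodo-3-methylphenol | Oc1cc(OCc2ccccc2)cc(C)c1I | intermediate
7 | 2,6-dimethoxytoluene | COc1cccc(OC)c1C | starting material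
8 | 2-(3,5-dimethoxy-4-methylphenyl)-4,4,5,5-tetramethyl-1,3,2-dioxaborolane | COc1cc(B2OC(C)(C)C(C)(C)O2)cc(OC)c1C | intermediate
9 | 5-iodo-1,3-dimethoxy-2-methylbenzene | COc1cc(I)cc(OC)c1C | intermediate
10 | [(6-iodo-2,4-dimethoxy-3-methylphenyl)methylidene]dimethylazanium chloride | C[N+](C)=Cc1c(I)cc(OC)c(C)c1OC.[Cl-] | intermediate
11 | 6-iodo-2,4-dimethoxy-3-methylbenzaldehyde | O=Cc1c(I)cc(OC)c(C)c1OC | intermediate
12 | 1-iodo-3,5-dimethoxy-2,4-dimethylbenzene | Cc1c(I)cc(OC)c(C)c1OC | intermediate
13 | 5-iodo-2,4-dimethylbenzene-1,3-diol | Cc1c(I)cc(O)c(C)c1O | intermediate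
14 | 1,3-bis(benzyloxy)-5-iodo-2,4-dimethylbenzene | Ic1cc(OCc2ccccc2)c(C)c(OCc2ccccc2)c1C | intermediate
15 | methyl pent-4-ynoate | COC(=O)CCC#C | starting material
16 | methyl 5-[4-(benzyloxy)-2-hydroxy-6-methylphenyl]pent-4-ynoate | COC(=O)CCC#Cc1c(C)cc(OCc2ccccc2)cc1O | intermediate
17 | methyl 3-[6-(benzyloxy)-3-[3,5-bis(benzyloxy)-2,4-dimethylphenyl]-4-methyl-1-benzofuran-2-yl]propanoate | COC(=O)CCc1oc2cc(OCc3ccccc3)cc(C)c2c1-c1cc(OCc2ccccc2)c(C)c(OCc2ccccc2)c1C | intermediate
18 | talarominine A | COC(=O)CCc1oc2cc(O)cc(C)c2c1-c1cc(O)c(C)c(O)c1C | target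

**Step count**
Total step count: 12.
Longest linear sequence: 7 steps (1–5, 11, 12). The branch 6–10, 11, 12 has the same length.

**Steps most likely to fail**

**Step 11.**
- What may go wrong: both partners carry a methyl group next to the reacting carbon. Binding of the arylpalladium iodide to the alkyne may then be slower than proton-terminated cycloisomerisation of the alkynylphenol. Oxidative dimerisation of the alkyne, or Sonogashira consumption of the aryl iodide by leftover alkyne, may also drain the components.
- Fallback, from 16 and 14 back to 17: the ring closure and the arylation are separated.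
- The Sonogashira stage is stopped at room temperature and 16 is isolated.
- I2 and NaHCO3 in MeCN at rt should close the furan by 5-endo-dig iodocyclisation to methyl 3-[6-(benzyloxy)-3-iodo-4-methyl-1-benzofuran-2-yl]propanoate F1.
- In parallel, Miyaura borylation of 14 (B2pin2, PdCl2(dppf), KOAc, dioxane, 90 °C) should give 2-[3,5-bis(benzyloxy)-2,4-dimethylphenyl]-4,4,5,5-tetramethyl-1,3,2-dioxaborolane F2.
- Suzuki–Miyaura coupling of the two (Pd(OAc)2, SPhos, K3PO4, toluene with a little water, 90 °C) then leads to 17.

**Step 4.**
- What may go wrong: further iodination of the electron-rich ring at its C–H positions, simple protodecarboxylation, or iodine-promoted loss of the MOM acetal at the reaction temperature.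
- Fallback, from 4 back to 5: the carboxyl carbon is kept as the position marker but is exchanged through nitrogen.
- DPPA and Et3N in toluene should give 4-(benzyloxy)-2-(methoxymethoxy)-6-methylbenzoyl azide F3.
- Curtius rearrangement at 90 °C converts this to 5-(benzyloxy)-2-isocyanato-1-(methoxymethoxy)-3-methylbenzene F4.
- Aqueous KOH in THF hydrolyses F4 to 4-(benzyloxy)-2-(methoxymethoxy)-6-methylaniline F5.
- Aprotic Sandmeyer-type diazotisation–iodination (isoamyl nitrite, I2, MeCN, 60 °C), which spares the acetal, returns to 5.

**Step 7.**
- What may go wrong: sluggish attack of the bulky chloroiminium ion at the position wedged between iodine and methoxy. Forcing conditions could then cause O-demethylation or loss of iodine.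
- Fallback, from 8 (isolated after the borylation half of step 6) back to 12: the methyl group is brought in by cross-coupling while boron still masks the iodine.
- NBS in MeCN at 0 °C, a small electrophile, should brominate para to a methoxy group to give 2-(2-bromo-3,5-dimethoxy-4-methylphenyl)-4,4,5,5-tetramethyl-1,3,2-dioxaborolane F6.
- Base-free Negishi coupling (MeZnCl, PdCl2(dppf), THF, 60 °C), under which the boronate does not transmetalate, should give 2-(3,5-dimethoxy-2,4-dimethylphenyl)-4,4,5,5-tetramethyl-1,3,2-dioxaborolane F7.
- The copper-catalysed iododeboronation of step 6 (CuI, 1,10-phenanthroline, KI, air, MeOH/H2O, 80 °C) then gives 12. Steps 7 and 8 are bypassed.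

**Further compounds**
F1 | step 11 | methyl 3-[6-(benzyloxy)-3-iodo-4-methyl-1-benzofuran-2-yl]propanoate | COC(=O)CCc1oc2cc(OCc3ccccc3)cc(C)c2c1I
F2 | step 11 | 2-[3,5-bis(benzyloxy)-2,4-dimethylphenyl]-4,4,5,5-tetramethyl-1,3,2-dioxaborolane | Cc1c(OCc2ccccc2)cc(B2OC(C)(C)C(C)(C)O2)c(C)c1OCc1ccccc1
F3 | step 4 | 4-(benzyloxy)-2-(methoxymethoxy)-6-methylbenzoyl azide | COCOc1cc(OCc2ccccc2)cc(C)c1C(=O)N=[N+]=[N-]
F4 | step 4 | 5-(benzyloxy)-2-isocyanato-1-(methoxymethoxy)-3-methylbenzene | COCOc1cc(OCc2ccccc2)cc(C)c1N=C=O
F5 | step 4 | 4-(benzyloxy)-2-(methoxymethoxy)-6-methylaniline | COCOc1cc(OCc2ccccc2)cc(C)c1N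
F6 | step 7 | 2-(2-bromo-3,5-dimethoxy-4-methylphenyl)-4,4,5,5-tetramethyl-1,3,2-dioxaborolane | COc1cc(B2OC(C)(C)C(C)(C)O2)c(Br)c(OC)c1C
F7 | step 7 | 2-(3,5-dimethoxy-2,4-dimethylphenyl)-4,4,5,5-tetramethyl-1,3,2-dioxaborolane | COc1cc(B2OC(C)(C)C(C)(C)O2)c(C)c(OC)c1C
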